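**Strategy.** The route rests on cutting the bond between the benzylic CH2 (side-chain C1') and the aromatic carbon that lies between two phenolic hydroxyls. Seen this way, the C10 side chain is (S)-linalool: C1'–C2' is its vinyl group and the tertiary carbinol C3' is already in place. The key step is a one-flask 9-BBN hydroboration/B-alkyl Suzuki–Miyaura coupling that adds hydrogen and the acylphloroglucinol ring across that vinyl group anti-Markovnikov, distinguishes it from the trisubstituted C6'=C7' alkene and leaves C3' untouched. Its precursors are (S)-linalool, made from geraniol by Sharpless epoxidation and reductive epoxide opening, and the tris-MOM ether of 3-iodophlorisobutyrophenone.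

Key step: step 7

Remark: the carbinol carbon of the target is S (OH > CH2CH2Ar > CH2CH2CH=C(CH3)2 > CH3). It has the same spatial arrangement and the same descriptor as C3 of (S)-linalool and of (2S,3S)-2,3-epoxygeraniol. (S)-Linalool is made, not bought, so that its enantiomeric purity is defined by the Sharpless step.

**Route**

Step 1
Reactants: 1 phloroglucinol (benzene-1,3,5-triol); 2 isobutyryl chloride (2-methylpropanoyl chloride)
Product: 3 phlorisobutyrophenone, 2-methyl-1-(2,4,6-trihydroxyphenyl)propan-1-one
Conditions: AlCl3 (4 equiv), PhNO2/CH2Cl2, 0 °C → 50 °C; then ice, 1 M HCl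
Reagents that add atoms: none
Why: Friedel–Crafts acylation of the triply activated ring should stop at the mono-ketone, because the aluminium-chelated ortho-hydroxy aryl ketone is deactivated towards a second acylation.

Step 2
Reactants: 3 phlorisobutyrophenone
Product: 4 2-methyl-1-[2,4,6-tris(methoxymethoxy)phenyl]propan-1-one
Conditions: NaH (3.6 equiv), MOMCl (3.6 equiv), DMF, 0 °C → rt
Reagents that add atoms: chloromethyl methyl ether (MOMCl), COCCl
Why: Williamson-type O-alkylation, in which the hard electrophile MOMCl should react at oxygen of the fully deprotonated triphenoxide, NaH breaking the hydrogen bonds of the two ortho hydroxyls to the ketone so that all three positions are capped.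

Step 3
Reactants: 4 tris-MOM ketone
Product: 5 1-[3-iodo-2,4,6-tris(methoxymethoxy)phenyl]-2-methylpropan-1-one
Conditions: NIS (1.05 equiv), MeCN, 0 °C → rt, dark
Reagents that add atoms: N-iodosuccinimide (NIS), O=C1CCC(=O)N1I
Why: Electrophilic aromatic iodination at one of the two equivalent ring CH positions, each activated by three alkoxy groups, should stop at the mono-iodide because iodine deactivates the ring and forces the flanking OMOM groups out of conjugation.

Step 4
Reactants: 6 geraniol
Product: 7 (2S,3S)-2,3-epoxygeraniol
Conditions: Ti(OiPr)4 (5 mol %), L-(+)-diethyl tartrate (7.5 mol %), t-BuOOH (anhydrous, 2 equiv), 4 Å MS, CH2Cl2, −20 °C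
Reagents that add atoms: tert-butyl hydroperoxide, CC(C)(C)OO
Why: Sharpless asymmetric epoxidation, in which the titanium–L-(+)-tartrate complex binds the allylic hydroxyl and delivers oxygen only to the C2=C3 alkene (the C6=C7 alkene has no directing group) on the face that gives the 2S,3S epoxide, which fixes the later carbinol carbon C3 as S.

Step 5
Reactants: 7 (2S,3S)-2,3-epoxygeraniol
Product: 8 (2S,3R)-3-(iodomethyl)-2-methyl-2-(4-methylpent-3-en-1-yl)oxirane
Conditions: I2, PPh3, imidazole, THF, 0 °C, dark
Reagents that add atoms: iodine, II
Why: Appel reaction, in which SN2 displacement of the primary alkoxyphosphonium ion by iodide under imidazole buffering should leave the epoxide and both stereocentres untouched (the descriptor of the CH carbon changes only because iodine raises the rank of the CH2 group).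

Step 6
Reactants: 8 epoxy iodide
Product: 9 (S)-linalool, (3S)-3,7-dimethylocta-1,6-dien-3-ol
Conditions: Zn dust (activated), EtOH, reflux
Reagents that add atoms: none
Why: Reductive epoxide opening (Boord-type β-elimination of the organozinc formed at C1) cleaves only the C2–O bond, so the C3–O bond and its S configuration pass unchanged into the tertiary allylic alcohol.

Step 7
Reactants: 9 (S)-linalool; 5 aryl iodide
Product: 11 (S)-1-[3-(3-hydroxy-3,7-dimethyloct-6-en-1-yl)-2,4,6-tris(methoxymethoxy)phenyl]-2-methylpropan-1-one, via B-alkyl-9-BBN borane 10 (not isolated)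
Conditions: 9 (1.3 equiv), 9-BBN (0.5 M in THF, 2 equiv per 9), 0 °C → rt, 3 h; then degassed 3 M aq. K3PO4, 10 min; then 5 (1.0 equiv), Pd(OAc)2 (5 mol %), SPhos (10 mol %), THF, 60 °C
Reagents that add atoms: 9-borabicyclo[3.3.1]nonane (9-BBN), B1C2CCCC1CCC2 (its boron and carbon atoms stay in intermediate 10 only; 11 keeps only its hydrogen)
Why: 9-BBN adds syn and anti-Markovnikov across the monosubstituted C1=C2 vinyl group of 9 (boron on C1) to give 10; after the excess B–H is quenched by the aqueous base (so that it cannot reduce the ketone of 5), Pd(0)/SPhos inserts into the C–I bond of 5, the base-activated primary alkyl group passes from boron to palladium, and reductive elimination forms the bond between the ring carbon and the benzylic CH2. The closest known reaction type is the one-pot hydroboration/B-alkyl Suzuki–Miyaura coupling, which is established for vinyl tertiary carbinols and, with dialkylbiarylphosphine ligands, for di-ortho-substituted aryl halides. No ring is closed and no stereocentre is formed: the S carbinol carbon of 9 is two atoms away from the reacting carbon, none of its bonds is touched, and it is carried into 11 unchanged. The step needs chemoselectivity between the two alkenes and regioselectivity within the vinyl group; both are secured by the bulk of 9-BBN, which reacts far faster with a monosubstituted than with a trisubstituted alkene and places boron on the terminal carbon, away from the quaternary C3. The tertiary hydroxyl reacts only slowly with 9-BBN (the second equivalent covers this, and any B–O bond is hydrolysed by the aqueous phosphate), while the MOM acetals and the hindered ketone are inert to the basic coupling medium. β-Hydride elimination from the alkylpalladium intermediate, the main competing path, should be outrun by the fast reductive elimination that the bulky, electron-rich SPhos ligand enforces.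

Step 8
Reactants: 11 tris-MOM coupling product
Product: 12 1-{2,4,6-trihydroxy-3-[(3S)-3-hydroxy-3,7-dimethyloct-6-en-1-yl]phenyl}-2-methylpropan-1-one (target)
Conditions: ZnBr2 (3.3 equiv), n-PrSH (6.6 equiv), CH2Cl2, 0 °C → rt, 15 min; aq. NaHCO3
Reagents that add atoms: none
Why: Lewis acid/thiol transacetalisation (ZnBr2 activates each aryl MOM acetal and the thiol takes over the methoxymethyl group) should free the three phenols within minutes without strong protic acid, so that the tertiary alcohol and the trisubstituted alkene neither ionise nor cyclise onto a neighbouring hydroxyl.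

**Compound list**

1 | phloroglucinol (benzene-1,3,5-triol) | Oc1cc(O)cc(O)c1 | starting material
2 | isobutyryl chloride (2-methylpropanoyl chloride) | CC(C)C(=O)Cl | starting material
3 | phlorisobutyrophenone, 2-methyl-1-(2,4,6-trihydroxyphenyl)propan-1-one | CC(C)C(=O)c1c(O)cc(O)cc1O | intermediate
4 | 2-methyl-1-[2,4,6-tris(methoxymethoxy)phenyl]propan-1-one | CC(C)C(=O)c1c(OCOC)cc(OCOC)cc1OCOC | intermediate
5 | 1-[3-iodo-2,4,6-tris(methoxymethoxy)phenyl]-2-methylpropan-1-one (iodine between two OMOM groups) | CC(C)C(=O)c1c(OCOC)cc(OCOC)c(I)c1OCOC | intermediate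
6 | geraniol, (2E)-3,7-dimethylocta-2,6-dien-1-ol | CC(C)=CCC/C(C)=C/CO | starting material
7 | (2S,3S)-2,3-epoxygeraniol, [(2S,3S)-3-methyl-3-(4-methylpent-3-en-1-yl)oxiran-2-yl]methanol | CC(C)=CCC[C@]1(C)O[C@H]1CO | intermediate
8 | (2S,3R)-3-(iodomethyl)-2-methyl-2-(4-methylpent-3-en-1-yl)oxirane (iodide of 7, same spatial arrangement) | CC(C)=CCC[C@]1(C)O[C@H]1CI | intermediate
9 | (S)-linalool, (3S)-3,7-dimethylocta-1,6-dien-3-ol | CC(C)=CCC[C@](C)(O)C=C | intermediate
10 | (3R)-1-(9-borabicyclo[3.3.1]nonan-9-yl)-3,7-dimethyloct-6-en-3-ol (same spatial arrangement as 9; the descriptor changes only because boron ranks below carbon) | CC(C)=CCC[C@](C)(O)CCB1C2CCCC1CCC2 | intermediate (not isolated)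
11 | (S)-1-[3-(3-hydroxy-3,7-dimethyloct-6-en-1-yl)-2,4,6-tris(methoxymethoxy)phenyl]-2-methylpropan-1-one | CC(C)=CCC[C@](C)(O)CCc1c(OCOC)cc(OCOC)c(C(=O)C(C)C)c1OCOC | intermediate
12 | 1-{2,4,6-trihydroxy-3-[(3S)-3-hydroxy-3,7-dimethyloct-6-en-1-yl]phenyl}-2-methylpropan-1-one | CC(C)=CCC[C@](C)(O)CCc1c(O)cc(O)c(C(=O)C(C)C)c1O | target

**Step count and risks**

Total step count: 8 (the hydroboration is part of step 7).
Longest linear sequence: 5 steps (6 → 7 → 8 → 9 → 11 → 12; equally 1 → 3 → 4 → 5 → 11 → 12).

Steps most likely to fail:

1. Step 7. Transmetalation to the doubly ortho-alkoxylated arylpalladium may be slow, so that reduction of the C–I bond of 5 or β-hydride elimination of the alkyl group outruns the coupling. The fallback sets out from 5 and 9 and returns at 11. A Heck reaction of 5 with the vinyl group of 9 (Pd(OAc)2, n-Bu4NCl, NaHCO3, DMF, 80 °C) should give the (E)-styrene (S,E)-1-[3-(3-hydroxy-3,7-dimethylocta-1,6-dien-1-yl)-2,4,6-tris(methoxymethoxy)phenyl]-2-methylpropan-1-one F1, since the quaternary carbinol carbon allows β-hydride elimination only towards the ring. Diimide (2-nitrobenzenesulfonyl hydrazide, Et3N, CH2Cl2, rt), which reduces a 1,2-disubstituted alkene faster than a trisubstituted one, should then saturate the styrene bond and give 11.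

2. Step 8. The Lewis acid may ionise the tertiary carbinol or activate the C6'=C7' alkene, with ring closure onto the ortho phenol (chroman) or onto the side-chain hydroxyl (tetrahydropyran), or the acetal para to the ketone may be cleaved incompletely. The fallback sets out from 3 and returns at 12; base-labile esters replace the acetals. Mono-iodination of 3 (NIS, MeCN, −20 °C) should give 1-(2,4,6-trihydroxy-3-iodophenyl)-2-methylpropan-1-one F2. PivCl, pyridine and DMAP should convert it into 2-iodo-4-(2-methylpropanoyl)benzene-1,3,5-triyl tris(2,2-dimethylpropanoate) F3. Coupling of F3 with borane 10 under the conditions of step 7 should give 2-[(3S)-3-hydroxy-3,7-dimethyloct-6-en-1-yl]-4-(2-methylpropanoyl)benzene-1,3,5-triyl tris(2,2-dimethylpropanoate) F4. K2CO3 in MeOH at rt under argon should then remove the three esters by transesterification and give 12, under conditions to which the tertiary alcohol and the alkene are inert.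

3. Step 3. A second iodination at the other, equivalent ring position may compete, or the iodonium source may strip a MOM group. The fallback sets out from 1 and returns at 5; it uses directed ortho-metalation, which functionalises one position at a time. NaH and MOMCl in DMF should convert 1 into 1,3,5-tris(methoxymethoxy)benzene F5. n-BuLi (THF, 0 °C) followed by isobutyraldehyde should give racemic 2-methyl-1-[2,4,6-tris(methoxymethoxy)phenyl]propan-1-ol F6. n-BuLi (2.2 equiv, THF, 0 °C) followed by I2 should lithiate and iodinate between two OMOM groups and give racemic 1-[3-iodo-2,4,6-tris(methoxymethoxy)phenyl]-2-methylpropan-1-ol F7. Dess–Martin periodinane in CH2Cl2 should oxidise the carbinol and give 5.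

**Further compounds**

F1 | step 7 | (S,E)-1-[3-(3-hydroxy-3,7-dimethylocta-1,6-dien-1-yl)-2,4,6-tris(methoxymethoxy)phenyl]-2-methylpropan-1-one | CC(C)=CCC[C@](C)(O)/C=C/c1c(OCOC)cc(OCOC)c(C(=O)C(C)C)c1OCOC
F2 | step 8 | 1-(2,4,6-trihydroxy-3-iodophenyl)-2-methylpropan-1-one | CC(C)C(=O)c1c(O)cc(O)c(I)c1O
F3 | step 8 | 2-iodo-4-(2-methylpropanoyl)benzene-1,3,5-triyl tris(2,2-dimethylpropanoate) | CC(C)C(=O)c1c(OC(=O)C(C)(C)C)cc(OC(=O)C(C)(C)C)c(I)c1OC(=O)C(C)(C)C
F4 | step 8 | 2-[(3S)-3-hydroxy-3,7-dimethyloct-6-en-1-yl]-4-(2-methylpropanoyl)benzene-1,3,5-triyl tris(2,2-dimethylpropanoate) | CC(C)=CCC[C@](C)(O)CCc1c(OC(=O)C(C)(C)C)cc(OC(=O)C(C)(C)C)c(C(=O)C(C)C)c1OC(=O)C(C)(C)C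
F5 | step 3 | 1,3,5-tris(methoxymethoxy)benzene | COCOc1cc(OCOC)cc(OCOC)c1
F6 | step 3 | 2-methyl-1-[2,4,6-tris(methoxymethoxy)phenyl]propan-1-ol (racemic) | CC(C)C(O)c1c(OCOC)cc(OCOC)cc1OCOC
F7 | step 3 | 1-[3-iodo-2,4,6-tris(methoxymethoxy)phenyl]-2-methylpropan-1-ol (racemic) | CC(C)C(O)c1c(OCOC)cc(OCOC)c(I)c1OCOC
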